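## The problem

Gnetofuran A (24) is a trans-2-aryl-3-hydroxymethyl-2,3-dihydrobenzofuran of (2R,3S) configuration. Ring A is a guaiacyl group on C2. The benzo ring (ring B) carries a methoxy group at C7, ortho to O1, and an (E)-3,5-dihydroxystyryl group at C5, para to O1. The only stereocentres are the adjacent C2 and C3. Their trans relationship is the thermodynamic one, so the real task is the absolute configuration. C2 is a benzylic ether para to a phenol and can ionise to a quinone methide, whereas C3 cannot epimerise; C3 can therefore correct C2, but not the reverse. The free phenols, the resorcinol, the electron-rich stilbene and the C2–O1 bond rule out hydrogenolysis, strong oxidants, and hot acid or base late in the route. Ring B is tetrasubstituted in a 1,2,3,5 pattern, which is awkward to reach by substitution on a preformed benzofuran. The enabling feature is that O1, C2, C3, C3a and C7a are the ring atoms of a trans-4,5-disubstituted γ-butyrolactone, with C7a as the carbonyl carbon and C3a as the α-carbon. Such a lactone is available with both stereocentres from an auxiliary aldol. Its enol derivative is a two-carbon partner onto which C4–C7 can be delivered by a 2-pyrone that already carries handles for the C5 and C7 substituents.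

## Retrosynthesis

**24 back to 23.** The last operation is removal of protecting groups only. The three phenols are masked as methoxymethyl ethers and the primary alcohol as a tert-butyldimethylsilyl ether in 23, so one mild acid treatment frees all four. Aryl silyl ethers were rejected for the phenols because they would not survive the hydroperoxide and hot methoxide steps; benzyl ethers were rejected because the stilbene excludes hydrogenolysis. The forward step must not ionise C2–O1 irreversibly.

**23 back to 20 and 22.** The stilbene double bond is cut by a Horner–Wadsworth–Emmons disconnection into phosphonate 20 and aldehyde 22. A Heck cut is not available because the pyrone delivers a carboxyl carbon at C5, not a halide. Placing the phosphonate on the benzofuran half makes the resorcinol half a one-step compound (22 from 21) and keeps the total count lower than the reverse polarity. The forward reaction must give the E isomer, which benzylic phosphonates do reliably.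

**20 back to 16.** Phosphonate 20 comes from bromide 19, alcohol 18 and ester 17 by functional-group changes at the C5 carbon. The C7 methoxy group of 17 is traced to the bromide of 16 by a copper-mediated exchange. Bromine is kept in the pyrone, not methoxy, because a 3-bromo-2-pyrone is an established electron-poor diene, whereas a 3-methoxy group would deactivate it. The forward steps require only groups stable to methoxide and hydride, which the methoxymethyl ether and the alkyl silyl ether are.

**16 back to 11 and 13 (key disconnection).** Bonds C3a–C4 and C7–C7a are cut, with CO2 and silanol added back notionally. This takes ring B apart into lactone ketene silyl acetal 11 and methyl 3-bromocoumalate 13. The neighbouring cuts (O1–C2 by cycloetherification, C3–C3a by aryl migration) each leave a stereocentre to be set during ring closure. This cut leaves both stereocentres untouched in a saturated ring and reduces a tetrasubstituted arene to two small pieces. The forward reaction must be regioselective (acetal carbon to pyrone C3) and must expel the silyloxy group, not the ring oxygen.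

**11 back to 7; 13 back to 12.** Ketene silyl acetal 11 is the O-silylated enolate of lactone 10. Lactone 10 is the silyl ether of hydroxymethyl lactone 9, which comes from acid 8 by borane reduction, and 8 from acyl oxazolidinone 7 by hydroperoxide cleavage. Pyrone 13 is the bromination product of methyl coumalate 12. These are routine steps; the only demand is chemoselectivity for the exocyclic carbonyl over the lactone.

**7 back to 5 and 2; 5 back to 3 and 4; 2 back to 1.** The C2–C3 bond (target numbering) and the lactone C–O bond are cut by an Evans syn-aldol of succinate imide 5 with protected vanillin 2, through adduct 6, followed by lactonisation. The syn adduct closes to the trans lactone, and the (R)-auxiliary 3 gives the (2R,3S) series. Imide 5 is the N-acylation product of 3 with the commercial half-ester chloride 4; aldehyde 2 is vanillin 1 with its phenol protected. One reliable reaction therefore sets both stereocentres from achiral carbon fragments.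

## Roads not taken

**Alternative 1: flavanone ring contraction by oxidative 1,2-aryl shift.** The cut is C3–C3a. An enantioenriched flavanone A1 would be treated with PhI(OAc)2 and H2SO4 in trimethyl orthoformate. Trivalent iodine attacks C3 of the enol ether, ring B migrates from the ketal carbon to C3, and the former carbonyl carbon leaves the ring as a methyl ester, giving trans ester A2.
- Merits: the C7 methoxy group is present from the start, the C5 bromide of A2 allows a one-step Heck coupling (Pd(OAc)2) to the stilbene, and the sequence is clearly shorter than the chosen one.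
- Weak points: the single source of chirality is the flavanone C2 centre, which racemises by reversible opening to the 2'-hydroxychalcone in just the strongly acidic medium the rearrangement needs. The electron-rich C2 aryl group can migrate instead (the isoflavone pathway), which the pivalate only partly suppresses. The new C3 centre is α to an ester and benzylic.
- Comparison: this road wins on step count. The chosen plan offers instead two stereocentres fixed by an auxiliary aldol before ring B exists and never enolisable afterwards.

**Alternative 2: intramolecular Diels–Alder reaction of a styrylpyrone.** Here C3a–C7a and C4–C5 are cut. A 3-alkoxy-4-methoxy-6-styryl-2-pyrone A3, carrying a chiral homopropargylic ether on its C3 oxygen, would be heated so that the pyrone adds across the tethered terminal alkyne and loses CO2, giving the tetrasilyl ether A4 directly.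
- Merits: ring B, the dihydrofuran ring and the stilbene appear in one step, no late methoxylation or olefination is needed, and the regiochemistry is fixed by the tether. In convergence this plan is superior.
- Weak points: the difficulty moves to A3. The ether between a 3-hydroxypyrone and a secondary, electron-rich benzylic carbon must be made without ionisation at that carbon. The pyrone is electron-rich and the alkyne unactivated, so temperatures are expected at which the styryl group and the aryl silyl ethers are at risk.
- Comparison: the chosen plan forms the C2–O bond inside an aldol and lactonisation, where it cannot ionise, and uses an electronically matched intermolecular cycloaddition. It pays with a longer end-game.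

**Alternative 3: quinone methide cycloetherification.** The cut is O1–C2. Ag2O (monovalent silver) would oxidise the free guaiacyl phenol of the enantioenriched 2,3-diarylpropanol silyl ether A5 to its para-quinone methide, and the ortho phenol of ring B would add to the methide carbon to give A6.
- Merits: the route is biomimetic, needs one stereocentre only (C3 directs C2 to the trans product), and A6 already carries the C7 methoxy and C5 ester, so the bromide exchange is avoided. It is probably two or three steps shorter.
- Weak points: a quinone methide with a hydrogen on the adjacent carbon can tautomerise to the 4-hydroxystyrene, which destroys the only stereocentre. Phenoxyl radical coupling competes with methide formation for a guaiacol with a free ortho position. The enantioenriched diarylpropanol needs its own auxiliary alkylation.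
- Comparison: the chosen plan uses no oxidation of a free phenol and sets both centres by one well-understood reaction. It pays with the extra C7 methoxylation.

Key step: step 9

Remark on the chemistry: methyl 4-chloro-4-oxobutanoate (4) and (R)-4-benzyl-1,3-oxazolidin-2-one (3) are taken as commercial. The sp3 centres that are formed and destroyed in 14 and 15 are left undefined.

## Route

Step 1
Reactants: 1 vanillin
Product: 2 3-methoxy-4-(methoxymethoxy)benzaldehyde
Conditions: MOMCl, iPr2NEt, CH2Cl2, 0 °C to rt
Reagents that add atoms: chloromethyl methyl ether, COCCl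
Why: O-alkylation of the phenol by the reactive α-chloro ether; the acetal ether is stable to every basic, hydridic and thermal step that follows.

Step 2
Reactants: 3 (R)-4-benzyl-1,3-oxazolidin-2-one; 4 methyl 4-chloro-4-oxobutanoate
Product: 5 methyl 4-[(4R)-4-benzyl-2-oxo-1,3-oxazolidin-3-yl]-4-oxobutanoate
Conditions: nBuLi, THF, −78 °C; then 4, −78 to 0 °C
Reagents that add atoms: none
Why: N-acylation of the lithiated oxazolidinone; the acid chloride reacts far faster than the methyl ester, so the half-ester imide is formed cleanly.

Step 3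
Reactants: 5 methyl 4-[(4R)-4-benzyl-2-oxo-1,3-oxazolidin-3-yl]-4-oxobutanoate; 2 3-methoxy-4-(methoxymethoxy)benzaldehyde
Product: 7 (4R)-4-benzyl-3-{(2R,3R)-2-[3-methoxy-4-(methoxymethoxy)phenyl]-5-oxooxolane-3-carbonyl}-1,3-oxazolidin-2-one, via syn-aldol adduct 6 (not isolated)
Conditions: Bu2BOTf, iPr2NEt, CH2Cl2, −78 to 0 °C; 2, −78 to 0 °C; pH 7 buffer, MeOH, H2O2, 0 °C; then PPTS (cat.), PhMe, 60 °C
Reagents that add atoms: none
Why: Evans syn-aldol: soft enolisation occurs only at the imide α-carbon to give the Z boron enolate, which adds through a Zimmerman–Traxler chair on the face away from the benzyl group, so the (R)-auxiliary sets both centres as (3R,4R) in 6. The new hydroxyl then closes onto the methyl ester with retention; acyl and aryl groups lie trans on the lactone, which is also the thermodynamic arrangement.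

Step 4
Reactants: 7 (4R)-4-benzyl-3-{(2R,3R)-2-[3-methoxy-4-(methoxymethoxy)phenyl]-5-oxooxolane-3-carbonyl}-1,3-oxazolidin-2-one
Product: 8 (2R,3R)-2-[3-methoxy-4-(methoxymethoxy)phenyl]-5-oxooxolane-3-carboxylic acid
Conditions: LiOH, H2O2, THF/H2O, 0 °C; Na2SO3; HCl to pH 2
Reagents that add atoms: lithium hydroperoxide (from LiOH and H2O2), [Li+].[O-]O
Why: Hydroperoxide cleaves the exocyclic imide carbonyl selectively and returns auxiliary 3; any lactone opened by hydroxide re-closes with retention on acidification, and the trans acid is the stable epimer.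

Step 5
Reactants: 8 (2R,3R)-2-[3-methoxy-4-(methoxymethoxy)phenyl]-5-oxooxolane-3-carboxylic acid
Product: 9 (4S,5R)-4-(hydroxymethyl)-5-[3-methoxy-4-(methoxymethoxy)phenyl]oxolan-2-one
Conditions: BH3·SMe2, THF, 0 °C to rt; MeOH
Reagents that add atoms: none
Why: Borane reduces a carboxylic acid through its acyloxyborane much faster than a lactone, the standard chemoselective reduction of paraconic acids; the neutral medium avoids translactonisation.

Step 6
Reactants: 9 (4S,5R)-4-(hydroxymethyl)-5-[3-methoxy-4-(methoxymethoxy)phenyl]oxolan-2-one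
Product: 10 (4S,5R)-4-[(tert-butyldimethylsilyloxy)methyl]-5-[3-methoxy-4-(methoxymethoxy)phenyl]oxolan-2-one
Conditions: TBSCl, imidazole, DMF, rt
Reagents that add atoms: tert-butyldimethylsilyl chloride, CC(C)(C)[Si](C)(C)Cl
Why: Standard silylation of a primary alcohol; it removes the only acidic proton besides the lactone α-hydrogens and blocks translactonisation.

Step 7
Reactants: 10 (4S,5R)-4-[(tert-butyldimethylsilyloxy)methyl]-5-[3-methoxy-4-(methoxymethoxy)phenyl]oxolan-2-one
Product: 11 (4S,5R)-2-(tert-butyldimethylsilyloxy)-4-[(tert-butyldimethylsilyloxy)methyl]-5-[3-methoxy-4-(methoxymethoxy)phenyl]-4,5-dihydrofuran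
Conditions: LiN(iPr)2, THF, −78 °C; TBSCl, DMPU, −78 to 0 °C; pentane, filtration, used crude
Reagents that add atoms: tert-butyldimethylsilyl chloride, CC(C)(C)[Si](C)(C)Cl
Why: Kinetic enolisation at the only α-methylene and O-silylation in the presence of a dipolar cosolvent, as in ketene silyl acetal formation for Ireland–Claisen rearrangements; no leaving group sits β to the enolate and neither stereocentre is touched.

Step 8
Reactants: 12 methyl coumalate
Product: 13 methyl 3-bromo-2-oxo-2H-pyran-5-carboxylate
Conditions: Br2, CH2Cl2, 0 °C to rt; then Et3N, 0 °C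
Reagents that add atoms: bromine, BrBr
Why: Bromine addition and dehydrobromination, the usual route to 3-bromo-2-pyrones; C3 is the only nucleophilic ring carbon left once C5 carries the ester.

Step 9
Reactants: 11 (4S,5R)-2-(tert-butyldimethylsilyloxy)-4-[(tert-butyldimethylsilyloxy)methyl]-5-[3-methoxy-4-(methoxymethoxy)phenyl]-4,5-dihydrofuran; 13 methyl 3-bromo-2-oxo-2H-pyran-5-carboxylate
Product: 16 methyl (2R,3S)-7-bromo-3-[(tert-butyldimethylsilyloxy)methyl]-2-[3-methoxy-4-(methoxymethoxy)phenyl]-2,3-dihydro-1-benzofuran-5-carboxylate, via bridged lactone adduct 14 (not isolated), via cyclohexadiene ketal 15 (not isolated)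
Conditions: PhMe, 25 to 110 °C, sealed tube
Reagents that add atoms: none
Why: Inverse-electron-demand Diels–Alder benzannulation: the electron-rich ketene silyl acetal adds across C3 and C6 of the electron-poor pyrone in a strongly asynchronous [4+2] step to give bridged lactone 14, retro-[4+2] loss of CO2 gives diene ketal 15, and loss of tBuMe2SiOH aromatises ring B. The closest known reaction type is the conversion of coumalates and 3-bromo-2-pyrones with ketene acetals into aryl ethers by cycloaddition, decarboxylation and loss of an alkoxy group. Ring B is the only ring closed, by intermolecular [4+2] cycloaddition forming C3a–C4 and C7–C7a, while the dihydrofuran ring is carried through intact. No lasting stereocentre is created: the sp3 centres of 14 and 15 vanish on aromatisation, and C2 and C3 come unchanged from lactone 10 because neither is enolisable here. The required regiochemistry (nucleophilic C3a to pyrone C6, acetal carbon C7a to pyrone C3) follows from the C5 ester, which makes C6 the vinylogous acceptor terminus, matched with the polarised ketene acetal; it places bromine at C7 and the ester at C5. The second selectivity needed is departure of the silyloxy group, not the ring oxygen, from 15: silanolate is the better leaving group and the ring oxygen the better donor to the developing oxocarbenium ion.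

Step 10
Reactants: 16 methyl (2R,3S)-7-bromo-3-[(tert-butyldimethylsilyloxy)methyl]-2-[3-methoxy-4-(methoxymethoxy)phenyl]-2,3-dihydro-1-benzofuran-5-carboxylate
Product: 17 methyl (2R,3S)-3-[(tert-butyldimethylsilyloxy)methyl]-7-methoxy-2-[3-methoxy-4-(methoxymethoxy)phenyl]-2,3-dihydro-1-benzofuran-5-carboxylate
Conditions: CuI (cat.), NaOMe, MeOH/DMF, 100 °C
Reagents that add atoms: sodium methoxide, C[O-].[Na+]
Why: Ullmann-type methoxylation of an aryl bromide catalysed by monovalent copper, long used for bromo-alkoxy benzoates and benzaldehydes; methoxide can only transesterify the methyl ester to itself, and the acetal and alkyl silyl ether tolerate it.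

Step 11
Reactants: 17 methyl (2R,3S)-3-[(tert-butyldimethylsilyloxy)methyl]-7-methoxy-2-[3-methoxy-4-(methoxymethoxy)phenyl]-2,3-dihydro-1-benzofuran-5-carboxylate
Product: 18 {(2R,3S)-3-[(tert-butyldimethylsilyloxy)methyl]-7-methoxy-2-[3-methoxy-4-(methoxymethoxy)phenyl]-2,3-dihydro-1-benzofuran-5-yl}methanol
Conditions: iBu2AlH, CH2Cl2, −78 to 0 °C; aq. KNaC4H4O6
Reagents that add atoms: none
Why: Full reduction of the aryl ester to the benzylic alcohol by excess aluminium hydride; no other reducible group is present.

Step 12
Reactants: 18 {(2R,3S)-3-[(tert-butyldimethylsilyloxy)methyl]-7-methoxy-2-[3-methoxy-4-(methoxymethoxy)phenyl]-2,3-dihydro-1-benzofuran-5-yl}methanol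
Product: 19 {[(2R,3S)-5-(bromomethyl)-7-methoxy-2-[3-methoxy-4-(methoxymethoxy)phenyl]-2,3-dihydro-1-benzofuran-3-yl]methoxy}(tert-butyl)dimethylsilane
Conditions: CBr4, PPh3, CH2Cl2, 0 °C
Reagents that add atoms: carbon tetrabromide, BrC(Br)(Br)Br
Why: Appel bromination of a primary benzylic alcohol under neutral conditions that spare the acetal and the silyl ether; the reactive bromide is used without storage.

Step 13
Reactants: 19 {[(2R,3S)-5-(bromomethyl)-7-methoxy-2-[3-methoxy-4-(methoxymethoxy)phenyl]-2,3-dihydro-1-benzofuran-3-yl]methoxy}(tert-butyl)dimethylsilane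
Product: 20 diethyl ({(2R,3S)-3-[(tert-butyldimethylsilyloxy)methyl]-7-methoxy-2-[3-methoxy-4-(methoxymethoxy)phenyl]-2,3-dihydro-1-benzofuran-5-yl}methyl)phosphonate
Conditions: P(OEt)3, 110 °C
Reagents that add atoms: triethyl phosphite, CCOP(OCC)OCC
Why: Michaelis–Arbuzov reaction; para-alkoxybenzyl bromides are among the most reactive substrates, so moderate heating suffices.

Step 14
Reactants: 21 3,5-dihydroxybenzaldehyde
Product: 22 3,5-bis(methoxymethoxy)benzaldehyde
Conditions: MOMCl, iPr2NEt, CH2Cl2, 0 °C to rt
Reagents that add atoms: chloromethyl methyl ether, COCCl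
Why: Double O-alkylation of the phenols; it removes the acidic protons that would quench the phosphonate anion and deactivate the aldehyde.

Step 15
Reactants: 20 diethyl ({(2R,3S)-3-[(tert-butyldimethylsilyloxy)methyl]-7-methoxy-2-[3-methoxy-4-(methoxymethoxy)phenyl]-2,3-dihydro-1-benzofuran-5-yl}methyl)phosphonate; 22 3,5-bis(methoxymethoxy)benzaldehyde
Product: 23 tert-butyl({(2R,3S)-5-[(E)-2-[3,5-bis(methoxymethoxy)phenyl]ethenyl]-7-methoxy-2-[3-methoxy-4-(methoxymethoxy)phenyl]-2,3-dihydro-1-benzofuran-3-yl}methoxy)dimethylsilane
Conditions: KOtBu, THF, 0 °C; then 22, 0 °C to rt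
Reagents that add atoms: none
Why: Horner–Wadsworth–Emmons olefination of a benzylic phosphonate with an aryl aldehyde, the standard E-selective stilbene synthesis; no other acidic or electrophilic site is present and neither ring stereocentre is base-labile.

Step 16
Reactants: 23 tert-butyl({(2R,3S)-5-[(E)-2-[3,5-bis(methoxymethoxy)phenyl]ethenyl]-7-methoxy-2-[3-methoxy-4-(methoxymethoxy)phenyl]-2,3-dihydro-1-benzofuran-3-yl}methoxy)dimethylsilane
Product: 24 gnetofuran A, 5-[(E)-2-[(2R,3S)-2-(4-hydroxy-3-methoxyphenyl)-3-(hydroxymethyl)-7-methoxy-2,3-dihydro-1-benzofuran-5-yl]ethenyl]benzene-1,3-diol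
Conditions: HCl (ca. 1 M), MeOH, 25 to 40 °C
Reagents that add atoms: none
Why: Acid-catalysed acetal exchange removes the three aryl methoxymethyl groups and methanolysis removes the primary silyl ether in one operation. Any reversible ionisation at C2 re-closes to the trans ring dictated by the fixed C3 centre.

## Compound list

1 | vanillin (4-hydroxy-3-methoxybenzaldehyde) | COc1cc(C=O)ccc1O | starting material
2 | 3-methoxy-4-(methoxymethoxy)benzaldehyde | COCOc1ccc(C=O)cc1OC | intermediate
3 | (R)-4-benzyl-1,3-oxazolidin-2-one | O=C1N[C@H](Cc2ccccc2)CO1 | starting material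
4 | methyl 4-chloro-4-oxobutanoate | COC(=O)CCC(Cl)=O | starting material
5 | methyl 4-[(4R)-4-benzyl-2-oxo-1,3-oxazolidin-3-yl]-4-oxobutanoate | COC(=O)CCC(=O)N1C(=O)OC[C@H]1Cc1ccccc1 | intermediate
6 | methyl (3R,4R)-3-[(4R)-4-benzyl-2-oxo-1,3-oxazolidine-3-carbonyl]-4-hydroxy-4-[3-methoxy-4-(methoxymethoxy)phenyl]butanoate (syn-aldol adduct) | COc1cc([C@H](O)[C@@H](CC(=O)OC)C(=O)N2C(=O)OC[C@H]2Cc2ccccc2)ccc1OCOC | intermediate
7 | (4R)-4-benzyl-3-{(2R,3R)-2-[3-methoxy-4-(methoxymethoxy)phenyl]-5-oxooxolane-3-carbonyl}-1,3-oxazolidin-2-one | COc1cc([C@@H]2OC(=O)C[C@H]2C(=O)N3C(=O)OC[C@H]3Cc3ccccc3)ccc1OCOC | intermediate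
8 | (2R,3R)-2-[3-methoxy-4-(methoxymethoxy)phenyl]-5-oxooxolane-3-carboxylic acid | COc1cc([C@@H]2OC(=O)C[C@H]2C(=O)O)ccc1OCOC | intermediate
9 | (4S,5R)-4-(hydroxymethyl)-5-[3-methoxy-4-(methoxymethoxy)phenyl]oxolan-2-one | COc1cc([C@@H]2OC(=O)C[C@H]2CO)ccc1OCOC | intermediate
10 | (4S,5R)-4-[(tert-butyldimethylsilyloxy)methyl]-5-[3-methoxy-4-(methoxymethoxy)phenyl]oxolan-2-one | COc1cc([C@@H]2OC(=O)C[C@H]2CO[Si](C)(C)C(C)(C)C)ccc1OCOC | intermediate
11 | (4S,5R)-2-(tert-butyldimethylsilyloxy)-4-[(tert-butyldimethylsilyloxy)methyl]-5-[3-methoxy-4-(methoxymethoxy)phenyl]-4,5-dihydrofuran | COc1cc([C@@H]2OC(O[Si](C)(C)C(C)(C)C)=C[C@H]2CO[Si](C)(C)C(C)(C)C)ccc1OCOC | intermediate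
12 | methyl coumalate (methyl 2-oxo-2H-pyran-5-carboxylate) | COC(=O)c1ccc(=O)oc1 | starting material
13 | methyl 3-bromo-2-oxo-2H-pyran-5-carboxylate | COC(=O)c1coc(=O)c(Br)c1 | intermediate
14 | bridged lactone adduct of 11 and 13: 2-oxabicyclo[2.2.2]oct-5-en-3-one with bromine on the bridgehead next to the lactone carbonyl, the methyl ester on the ring alkene, and the silyloxy tetrahydrofuran cis-fused across the new two-carbon bridge (acetal carbon on the brominated bridgehead) | COC(=O)C1=CC2(Br)C(=O)OC1C1[C@@H](CO[Si](C)(C)C(C)(C)C)[C@H](c3ccc(OCOC)c(OC)c3)OC12O[Si](C)(C)C(C)(C)C | intermediate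
15 | methyl (2R,3S)-7-bromo-7a-(tert-butyldimethylsilyloxy)-3-[(tert-butyldimethylsilyloxy)methyl]-2-[3-methoxy-4-(methoxymethoxy)phenyl]-2,3,3a,7a-tetrahydro-1-benzofuran-5-carboxylate (cis ring fusion, transient) | COC(=O)C1=CC2[C@@H](CO[Si](C)(C)C(C)(C)C)[C@H](c3ccc(OCOC)c(OC)c3)OC2(O[Si](C)(C)C(C)(C)C)C(Br)=C1 | intermediate
16 | methyl (2R,3S)-7-bromo-3-[(tert-butyldimethylsilyloxy)methyl]-2-[3-methoxy-4-(methoxymethoxy)phenyl]-2,3-dihydro-1-benzofuran-5-carboxylate | COc1cc([C@@H]2Oc3c(Br)cc(C(=O)OC)cc3[C@H]2CO[Si](C)(C)C(C)(C)C)ccc1OCOC | intermediate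
17 | methyl (2R,3S)-3-[(tert-butyldimethylsilyloxy)methyl]-7-methoxy-2-[3-methoxy-4-(methoxymethoxy)phenyl]-2,3-dihydro-1-benzofuran-5-carboxylate | COc1cc([C@@H]2Oc3c(OC)cc(C(=O)OC)cc3[C@H]2CO[Si](C)(C)C(C)(C)C)ccc1OCOC | intermediate
18 | {(2R,3S)-3-[(tert-butyldimethylsilyloxy)methyl]-7-methoxy-2-[3-methoxy-4-(methoxymethoxy)phenyl]-2,3-dihydro-1-benzofuran-5-yl}methanol | COc1cc([C@@H]2Oc3c(OC)cc(CO)cc3[C@H]2CO[Si](C)(C)C(C)(C)C)ccc1OCOC | intermediate
19 | {[(2R,3S)-5-(bromomethyl)-7-methoxy-2-[3-methoxy-4-(methoxymethoxy)phenyl]-2,3-dihydro-1-benzofuran-3-yl]methoxy}(tert-butyl)dimethylsilane | COc1cc([C@@H]2Oc3c(OC)cc(CBr)cc3[C@H]2CO[Si](C)(C)C(C)(C)C)ccc1OCOC | intermediate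
20 | diethyl ({(2R,3S)-3-[(tert-butyldimethylsilyloxy)methyl]-7-methoxy-2-[3-methoxy-4-(methoxymethoxy)phenyl]-2,3-dihydro-1-benzofuran-5-yl}methyl)phosphonate | COc1cc([C@@H]2Oc3c(OC)cc(CP(=O)(OCC)OCC)cc3[C@H]2CO[Si](C)(C)C(C)(C)C)ccc1OCOC | intermediate
21 | 3,5-dihydroxybenzaldehyde | O=Cc1cc(O)cc(O)c1 | starting material
22 | 3,5-bis(methoxymethoxy)benzaldehyde | COCOc1cc(C=O)cc(OCOC)c1 | intermediate
23 | tert-butyl({(2R,3S)-5-[(E)-2-[3,5-bis(methoxymethoxy)phenyl]ethenyl]-7-methoxy-2-[3-methoxy-4-(methoxymethoxy)phenyl]-2,3-dihydro-1-benzofuran-3-yl}methoxy)dimethylsilane | COc1cc([C@@H]2Oc3c(OC)cc(/C=C/c4cc(OCOC)cc(OCOC)c4)cc3[C@H]2CO[Si](C)(C)C(C)(C)C)ccc1OCOC | intermediate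
24 | gnetofuran A, 5-[(E)-2-[(2R,3S)-2-(4-hydroxy-3-methoxyphenyl)-3-(hydroxymethyl)-7-methoxy-2,3-dihydro-1-benzofuran-5-yl]ethenyl]benzene-1,3-diol | COc1cc([C@@H]2Oc3c(OC)cc(/C=C/c4cc(O)cc(O)c4)cc3[C@H]2CO)ccc1O | target

## Step count and risks

Total steps: 16. Longest linear sequence: 13 steps (1, 3, 4, 5, 6, 7, 9, 10, 11, 12, 13, 15, 16, from vanillin).

**Step 9 (key step).** The most likely failure is departure of the ring oxygen in place of the silyloxy group during aromatisation of 15, which opens the dihydrofuran. Less likely are collapse of the first-formed Michael-type zwitterion by silyl transfer before the second bond closes, and hydrolytic loss of 11 at the temperature needed for CO2 extrusion. The fallback sets out from 11 and 13 and returns at 16. If the ring oxygen leaves and the silyl group shifts to the liberated benzylic oxygen, the thermolysate contains the open-chain phenol methyl 3-bromo-5-{(1R,2S)-1,3-bis(tert-butyldimethylsilyloxy)-1-[3-methoxy-4-(methoxymethoxy)phenyl]propan-2-yl}-4-hydroxybenzoate F1. Catalytic camphorsulfonic acid in CH2Cl2 at 0 °C would ionise its para-alkoxybenzylic silyl ether. The free phenol then closes the ring in a cycloetherification of the SN1 type, with the fixed C3 centre steering C2 to the thermodynamic trans arrangement of 16. Inversion methods such as a Mitsunobu closure are excluded, since they would give the cis ring.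

**Step 7.** The risks are C-silylation in place of O-silylation, Claisen self-condensation of the lactone enolate, and hydrolysis of the ketene silyl acetal during handling. The fallback sets out from 10 and returns at 16, replacing the silyloxy leaving group by a thiolate. Lawesson's reagent in toluene would convert 10 into the thionolactone (4S,5R)-4-[(tert-butyldimethylsilyloxy)methyl]-5-[3-methoxy-4-(methoxymethoxy)phenyl]oxolane-2-thione F2. Deprotonation with LiN(iPr)2 and S-methylation with MeI, which is regioselective at sulfur, would give the ketene O,S-acetal (4S,5R)-4-[(tert-butyldimethylsilyloxy)methyl]-5-[3-methoxy-4-(methoxymethoxy)phenyl]-2-(methylsulfanyl)-4,5-dihydrofuran F3. This compound is hydrolytically robust; heated with 13 it would pass through the same cycloaddition and lose CO2 and methanethiol to give 16. The fallback costs one extra step.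

**Step 10.** The risks are hydrodebromination, saponification of the ester by adventitious hydroxide, and cleavage of the primary silyl ether by hot methoxide. The fallback sets out from 16 and returns at 17. Miyaura borylation (B2pin2, Pd(dppf)Cl2, KOAc, dioxane, 80 °C) would give the boronate methyl (2R,3S)-3-[(tert-butyldimethylsilyloxy)methyl]-2-[3-methoxy-4-(methoxymethoxy)phenyl]-7-(4,4,5,5-tetramethyl-1,3,2-dioxaborolan-2-yl)-2,3-dihydro-1-benzofuran-5-carboxylate F4. Oxidation with NaBO3 in aqueous THF would give the phenol methyl (2R,3S)-3-[(tert-butyldimethylsilyloxy)methyl]-7-hydroxy-2-[3-methoxy-4-(methoxymethoxy)phenyl]-2,3-dihydro-1-benzofuran-5-carboxylate F5. Methylation with MeI and K2CO3 in acetone would then give 17. This takes three mild steps in place of one hot one.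

**Step 16.** Once the para phenol is free, acid can ionise the C2–O1 benzylic ether, and the opened cation can be trapped by methanol; the electron-rich stilbene can also oligomerise under acid. The fallback sets out from 23 and returns at 24 without a Brønsted acid. Me3SiOTf with 2,2'-bipyridyl in CH2Cl2 at 0 °C, followed by water, would exchange the three aryl methoxymethyl groups for hydrolytically labile trimethylsilyl groups. This would give 5-[(E)-2-{(2R,3S)-3-[(tert-butyldimethylsilyloxy)methyl]-2-(4-hydroxy-3-methoxyphenyl)-7-methoxy-2,3-dihydro-1-benzofuran-5-yl}ethenyl]benzene-1,3-diol F6. Bu4NF buffered with acetic acid in THF would then remove the remaining alkyl silyl ether to give 24.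

## Further compounds

F1 | step 9 | methyl 3-bromo-5-{(1R,2S)-1,3-bis(tert-butyldimethylsilyloxy)-1-[3-methoxy-4-(methoxymethoxy)phenyl]propan-2-yl}-4-hydroxybenzoate | COc1cc([C@H](O[Si](C)(C)C(C)(C)C)[C@H](CO[Si](C)(C)C(C)(C)C)c2cc(C(=O)OC)cc(Br)c2O)ccc1OCOC
F2 | step 7 | (4S,5R)-4-[(tert-butyldimethylsilyloxy)methyl]-5-[3-methoxy-4-(methoxymethoxy)phenyl]oxolane-2-thione | COc1cc([C@@H]2OC(=S)C[C@H]2CO[Si](C)(C)C(C)(C)C)ccc1OCOC
F3 | step 7 | (4S,5R)-4-[(tert-butyldimethylsilyloxy)methyl]-5-[3-methoxy-4-(methoxymethoxy)phenyl]-2-(methylsulfanyl)-4,5-dihydrofuran | COc1cc([C@@H]2OC(SC)=C[C@H]2CO[Si](C)(C)C(C)(C)C)ccc1OCOC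
F4 | step 10 | methyl (2R,3S)-3-[(tert-butyldimethylsilyloxy)methyl]-2-[3-methoxy-4-(methoxymethoxy)phenyl]-7-(4,4,5,5-tetramethyl-1,3,2-dioxaborolan-2-yl)-2,3-dihydro-1-benzofuran-5-carboxylate | COc1cc([C@@H]2Oc3c(B4OC(C)(C)C(C)(C)O4)cc(C(=O)OC)cc3[C@H]2CO[Si](C)(C)C(C)(C)C)ccc1OCOC
F5 | step 10 | methyl (2R,3S)-3-[(tert-butyldimethylsilyloxy)methyl]-7-hydroxy-2-[3-methoxy-4-(methoxymethoxy)phenyl]-2,3-dihydro-1-benzofuran-5-carboxylate | COc1cc([C@@H]2Oc3c(O)cc(C(=O)OC)cc3[C@H]2CO[Si](C)(C)C(C)(C)C)ccc1OCOC
F6 | step 16 | 5-[(E)-2-{(2R,3S)-3-[(tert-butyldimethylsilyloxy)methyl]-2-(4-hydroxy-3-methoxyphenyl)-7-methoxy-2,3-dihydro-1-benzofuran-5-yl}ethenyl]benzene-1,3-diol | COc1cc([C@@H]2Oc3c(OC)cc(/C=C/c4cc(O)cc(O)c4)cc3[C@H]2CO[Si](C)(C)C(C)(C)C)ccc1O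
A1 | alternative 1 | 4-[(2R)-6-bromo-8-methoxy-4-oxo-3,4-dihydro-2H-chromen-2-yl]-2-methoxyphenyl 2,2-dimethylpropanoate (the flavanone) | COc1cc([C@@H]2Oc3c(OC)cc(Br)cc3C(=O)C2)ccc1OC(=O)C(C)(C)C
A2 | alternative 1 | methyl (2R,3R)-5-bromo-7-methoxy-2-[3-methoxy-4-(2,2-dimethylpropanoyloxy)phenyl]-2,3-dihydro-1-benzofuran-3-carboxylate (trans) | COc1cc([C@@H]2Oc3c(OC)cc(Br)cc3[C@H]2C(=O)OC)ccc1OC(=O)C(C)(C)C
A3 | alternative 2 | 6-[(E)-2-[3,5-bis(tert-butyldimethylsilyloxy)phenyl]ethenyl]-3-{[(1R,2S)-2-[(tert-butyldimethylsilyloxy)methyl]-1-[4-(tert-butyldimethylsilyloxy)-3-methoxyphenyl]but-3-yn-1-yl]oxy}-4-methoxy-2H-pyran-2-one | COc1cc([C@H](Oc2c(OC)cc(/C=C/c3cc(O[Si](C)(C)C(C)(C)C)cc(O[Si](C)(C)C(C)(C)C)c3)oc2=O)[C@@H](C#C)CO[Si](C)(C)C(C)(C)C)ccc1O[Si](C)(C)C(C)(C)C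
A4 | alternative 2 | tetrakis(tert-butyldimethylsilyl) ether of gnetofuran A | COc1cc([C@@H]2Oc3c(OC)cc(/C=C/c4cc(O[Si](C)(C)C(C)(C)C)cc(O[Si](C)(C)C(C)(C)C)c4)cc3[C@H]2CO[Si](C)(C)C(C)(C)C)ccc1O[Si](C)(C)C(C)(C)C
A5 | alternative 3 | methyl 3-[(2S)-1-(tert-butyldimethylsilyloxy)-3-(4-hydroxy-3-methoxyphenyl)propan-2-yl]-4-hydroxy-5-methoxybenzoate | COc1cc(C[C@H](CO[Si](C)(C)C(C)(C)C)c2cc(C(=O)OC)cc(OC)c2O)ccc1O
A6 | alternative 3 | methyl (2R,3S)-3-[(tert-butyldimethylsilyloxy)methyl]-2-(4-hydroxy-3-methoxyphenyl)-7-methoxy-2,3-dihydro-1-benzofuran-5-carboxylate | COc1cc([C@@H]2Oc3c(OC)cc(C(=O)OC)cc3[C@H]2CO[Si](C)(C)C(C)(C)C)ccc1O
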